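**Plan**

- Retrosynthesis: cut C15=C15' first (Wittig), then C7'–C8' (aldol; the carbinol is later oxidised to the enolised diketone). In each half, cut the alkenyl–alkenyl bond C10–C11 (C10'–C11') together with the methyl bond at C9 (C9') by methylalumination/cross-coupling with one common C11–C15 dienyl iodide. Last, cut C8–C9 (sp–sp coupling) and C7≡C8 (aldehyde homologation).
- Enabling feature: C9=C10 is a trisubstituted E alkene with its methyl (C19) on C9, bonded directly to the C7≡C8 triple bond on C6 of the cyclohexene ring (ring A). It is therefore the syn methyl–metal adduct of a ring-bound terminal buta-1,3-diyne.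
- Forward: ring A comes from safranal and the cyclopentane (ring B) from camphoric acid, so no carbocycle is built. The ring A diyne and the dienyl iodide are joined in step 9. The C8'–C15' aldehyde is made by the same reaction from propargyl alcohol and added to the ring B methyl ketone. The two C20 halves are united by the Wittig reaction, then desilylated.
- Stereochemistry: C3/C4 from catalytic asymmetric epoxidation of C3=C4 and anti opening by water; C5' from camphoric acid; C3' from carboxylate-tethered iodolactonisation followed by Mitsunobu inversion. Alkene geometry comes from syn carbometalation (C9, C9'), syn hydrozirconation (C11, C11'), the E enynol (C13, C13') and thermal equilibration after the Wittig step (C15).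

Key step: step 9

Assumption: carotenoid numbering is used for all fragments, and the facial sense of the epoxidation in step 2 is taken from the accepted model for cyclic cis-alkenes with one conjugating substituent (if the opposite sense were found, the (S,S) catalyst would be used and nothing else changes).

**Route**

Step 1
Reactants: 1 safranal
Product: 2 1-ethynyl-2,6,6-trimethylcyclohexa-1,3-diene
Conditions: Me3SiCHN2, n-BuLi, THF, -78 °C; then 1, -78 °C → rt (product kept in solution, volatile)
Reagents that add atoms: trimethylsilyldiazomethane, C[Si](C)(C)C=[N+]=[N-]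
Why: Colvin rearrangement: the lithiated silyldiazomethane adds to the aldehyde, Peterson elimination and loss of N2 give an alkylidene carbene, and its 1,2-hydrogen shift delivers the terminal alkyne (C7≡C8) without disturbing the diene.

Step 2
Reactants: 2 1-ethynyl-2,6,6-trimethylcyclohexa-1,3-diene
Product: 3 (1R,6S)-3-ethynyl-2,4,4-trimethyl-7-oxabicyclo[4.1.0]hept-2-ene, the (3S,4R)-epoxide in carotenoid numbering
Conditions: (R,R)-[N,N'-bis(3,5-di-tert-butylsalicylidene)cyclohexane-1,2-diaminato]MnCl (5 mol%), mCPBA, NMO, CH2Cl2, -78 °C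
Reagents that add atoms: 3-chloroperoxybenzoic acid (mCPBA), O=C(OO)c1cccc(Cl)c1
Why: Jacobsen–Katsuki epoxidation: the manganese-oxo species reacts with the cis-disubstituted, conjugated C3=C4 bond (cyclic 1,3-dienes are an established substrate class) and not with the hindered tetrasubstituted C5=C6 bond or the alkyne, and the (R,R) ligand is expected to deliver oxygen to the face that gives the (3S,4R) epoxide, which fixes C3.

Step 3
Reactants: 3 (3S,4R)-epoxide
Product: 4 (1S,2S)-4-ethynyl-3,5,5-trimethylcyclohex-3-ene-1,2-diol, the (3S,4S)-trans-diol in carotenoid numbering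
Conditions: HClO4 (cat.), THF–H2O, 0 °C
Reagents that add atoms: water, O
Why: Acid-catalysed epoxide hydrolysis: water attacks the allylic carbon C4 from the side opposite to the protonated oxygen (trans-diaxial opening), which inverts C4 to S while the C3–O bond and thus 3S are untouched, and attack at the other allylic terminus C6 is blocked because it is fully substituted and flanked by the gem-dimethyl group.

Step 4
Reactants: 4 (3S,4S)-trans-diol
Product: 5 (3S,4S)-bis(tert-butyldimethylsilyl) ether of 4 (ring A alkyne)
Conditions: TBSOTf, 2,6-lutidine, CH2Cl2, -78 → 0 °C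
Reagents that add atoms: tert-butyldimethylsilyl triflate, CC(C)(C)[Si](C)(C)OS(=O)(=O)C(F)(F)F
Why: Silylation with the silyl triflate and a hindered pyridine base is the standard way to cap both hydroxyls of a hindered trans-1,2-diol, and the ethers are inert to the copper, aluminium, zirconium and palladium chemistry that follows.

Step 5
Reactants: 5 ring A alkyne; 6 (bromoethynyl)trimethylsilane
Product: 7 trimethylsilyl-capped ring A buta-1,3-diyne
Conditions: CuCl (10 mol%), NH2OH·HCl, n-BuNH2, H2O–THF, 0 °C
Reagents that add atoms: none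
Why: Cadiot–Chodkiewicz coupling: the copper acetylide of 5 formed under amine/CuCl catalysis displaces bromide from the bromoalkyne to give the unsymmetrical diyne (C8–C9 bond), with hydroxylamine keeping copper monovalent so that oxidative homocoupling is suppressed.

Step 6
Reactants: 7 trimethylsilyl-capped diyne
Product: 8 (3S,4S)-bis-silyloxy ring A buta-1,3-diyne (terminal diyne)
Conditions: K2CO3 (cat.), MeOH–THF, 0 °C → rt; solution of 8 used at once
Reagents that add atoms: none
Why: Carbonate-catalysed methanolysis cleaves the alkynyl C–Si bond selectively, since the two secondary silyl ethers are stable to these conditions.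

Step 7
Reactants: 9 (E)-3-methylpent-2-en-4-yn-1-ol
Product: 10 tert-butyldimethylsilyl ether of 9
Conditions: TBSCl, imidazole, CH2Cl2, 0 °C → rt
Reagents that add atoms: tert-butyldimethylsilyl chloride, CC(C)(C)[Si](C)(C)Cl
Why: Routine silylation of a primary allylic alcohol (silyl chloride, imidazole).

Step 8
Reactants: 10 silylated enynol
Product: 12 (2E,4E)-5-iodo-3-methylpenta-2,4-dien-1-ol tert-butyldimethylsilyl ether, via alkenylzirconocene chloride 11 (not isolated)
Conditions: Cp2Zr(H)Cl, THF, rt, dark; then I2, 0 °C
Reagents that add atoms: iodine, II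
Why: Hydrozirconation–iodination: Cp2Zr(H)Cl adds H and Zr syn across the terminal alkyne with zirconium on the terminal carbon, and iodine cleaves the C–Zr bond with retention, so the new C4=C5 bond is E and the existing trisubstituted alkene is untouched.

Step 9
Reactants: 8 ring A buta-1,3-diyne; 13 trimethylaluminium; 12 dienyl iodide
Product: 15 tris-silyl ether of (3S,4S,9E,11E,13E)-3,4-dihydroxy-7,8-didehydroretinol (left half C1–C15), via (E)-alkenyldimethylalane 14 (not isolated)
Conditions: 13 (2.5 equiv), Cp2ZrCl2 (0.3 equiv), ClCH2CH2Cl, 0 °C → rt; then 12, ZnCl2 (co-catalyst), Pd(PPh3)4 (5 mol%), THF, rt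
Reagents that add atoms: none
Why: Me3Al and Cp2ZrCl2 form a methylzirconocene–aluminium species that adds methyl and metal in one syn four-centre step across the terminal C9≡C10 bond, methyl to the internal carbon C9 and aluminium to C10, so alane 14 has the 9E geometry by mechanism. Zerovalent palladium then inserts into the C–I bond of 12, the alkenyl group passes from aluminium via zinc to palladium, and reductive elimination forms C10–C11 with retention at both alkenyl carbons. The closest known reaction type is the zirconium-catalysed methylalumination of terminal alkynes and conjugated enynes followed in the same flask by palladium- and zinc-catalysed alkenyl–alkenyl coupling (Negishi carboalumination–cross-coupling). No ring closes and no stereocentre is made; the silyl ethers at C3 and C4 are spectators. The step needs addition at the terminal and not the internal triple bond, methyl at C9, and carbometalation ahead of C–H alumination: the free terminus is unhindered, whereas C7≡C8 is internal and lies between the C1 gem-dimethyl group and the C5 methyl of ring A, and the metal prefers the terminal carbon. Using the alane without isolation avoids handling a metalated or halogenated C9=C10 unit, the position at which 7,8-didehydro polyenes lose their E geometry most easily.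

Step 10
Reactants: 15 tris-silyl ether
Product: 16 (3S,4S)-3,4-bis(tert-butyldimethylsilyloxy)-7,8-didehydroretinol (C15 alcohol)
Conditions: HF·pyridine, pyridine, THF, 0 °C
Reagents that add atoms: none
Why: Selective desilylation: pyridine-buffered HF·pyridine cleaves the unhindered primary allylic silyl ether much faster than the two hindered secondary ones, and the buffer protects the acid-sensitive polyenyl alcohol.

Step 11
Reactants: 16 C15 alcohol
Product: 18 C15 triphenylphosphonium bromide of the left half, via C15 allylic bromide 17 (not isolated)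
Conditions: CBr4, PPh3, CH2Cl2, -20 °C; then PPh3, rt
Reagents that add atoms: triphenylphosphine, c1ccc(cc1)P(c1ccccc1)c1ccccc1; tetrabromomethane, BrC(Br)(Br)Br
Why: Appel bromination followed by quaternisation: the alcohol is converted under neutral conditions into the primary allylic bromide, which PPh3 displaces (SN2) in the same flask before it can ionise or isomerise.

Step 12
Reactants: 19 propargyl alcohol; 13 trimethylaluminium; 12 dienyl iodide
Product: 21 (2E,4E,6E)-8-(tert-butyldimethylsilyloxy)-2,6-dimethylocta-2,4,6-trien-1-ol (C8'–C15' unit), via aluminium alkoxide alkenylalane 20 (not isolated)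
Conditions: 13 (3 equiv), Cp2ZrCl2 (0.3 equiv), ClCH2CH2Cl, 0 °C → rt; then 12, ZnCl2 (co-catalyst), Pd(PPh3)4 (5 mol%), THF, rt
Reagents that add atoms: none
Why: Negishi carboalumination–cross-coupling as in step 9: propargyl alcohol reacts as its aluminium alkoxide, methyl and aluminium add syn with methyl on the internal carbon (C9'), and palladium/zinc-catalysed coupling with 12 proceeds with retention, giving the all-E trienol with only the C8' hydroxyl free.

Step 13
Reactants: 21 C8'–C15' trienol
Product: 22 (2E,4E,6E)-8-(tert-butyldimethylsilyloxy)-2,6-dimethylocta-2,4,6-trienal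
Conditions: MnO2 (excess), CH2Cl2, rt
Reagents that add atoms: none
Why: MnO2 oxidation of a primary allylic alcohol stops at the enal and does not isomerise the triene or touch the silyl ether.

Step 14
Reactants: 23 (1R,3S)-(+)-camphoric acid
Product: 24 dimethyl (1R,3S)-camphorate
Conditions: MeI, K2CO3, DMF, rt
Reagents that add atoms: iodomethane, CI
Why: Carboxylate O-alkylation (SN2 on iodomethane) esterifies both acids, including the hindered tertiary one that resists Fischer esterification, without touching either stereocentre.

Step 15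
Reactants: 24 dimethyl camphorate
Product: 25 (1S,3R)-3-(methoxycarbonyl)-2,2,3-trimethylcyclopentane-1-carboxylic acid
Conditions: KOH (1.05 equiv), MeOH–H2O, rt; then aq. HCl
Reagents that add atoms: potassium hydroxide, [K+].[OH-]
Why: Selective saponification: hydroxide attacks the secondary ester far faster than the tertiary ester on the fully substituted carbon, so only the secondary carboxyl is released; epimerisation at that carbon would not matter because the centre is removed in step 16.

Step 16
Reactants: 25 half ester
Product: 26 methyl (1R)-1,2,2-trimethylcyclopent-3-ene-1-carboxylate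
Conditions: Pb(OAc)4, Cu(OAc)2 (cat.), pyridine, benzene, 80 °C
Reagents that add atoms: none
Why: Kochi oxidative decarboxylation: Pb(OAc)4 generates the secondary ring radical and Cu(OAc)2 oxidises it to the alkene by loss of the only β-hydrogen available (the other neighbour is quaternary), a path faster than cationic rearrangement, and the quaternary stereocentre is not involved.

Step 17
Reactants: 26 alkene ester
Product: 27 (1R)-1,2,2-trimethylcyclopent-3-ene-1-carboxylic acid
Conditions: KOH, ethylene glycol–H2O, 140 °C; then aq. HCl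
Reagents that add atoms: potassium hydroxide, [K+].[OH-]
Why: Saponification of the hindered ester under forcing alkaline conditions is safe here because neither the isolated alkene nor the quaternary centre has an acidic hydrogen.

Step 18
Reactants: 27 alkene acid
Product: 28 (1S,4R,6S)-6-iodo-4,5,5-trimethyl-2-oxabicyclo[2.2.1]heptan-3-one
Conditions: I2, KI, NaHCO3, H2O–THF, rt, dark
Reagents that add atoms: iodine, II
Why: Iodolactonisation: the carboxylate opens the iodonium ion at the less hindered alkene carbon (the other one is neopentyl) from its own face, forming the bridged γ-lactone, so the new C–O bond (the future C3'–O) is cis to the carboxyl carbon by virtue of the tether.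

Step 19
Reactants: 28 iodolactone
Product: 29 (1R,4R)-4,5,5-trimethyl-2-oxabicyclo[2.2.1]heptan-3-one
Conditions: Bu3SnH, AIBN (cat.), benzene, 80 °C
Reagents that add atoms: none
Why: Radical chain dehalogenation with the tin hydride removes iodine and leaves the lactone and both stereocentres unchanged.

Step 20
Reactants: 29 bridged lactone
Product: 30 1-[(1R,4R)-4-hydroxy-1,2,2-trimethylcyclopentyl]ethan-1-one (cis hydroxy ketone)
Conditions: MeLi (1.05 equiv), Et2O, -78 °C; then H2O
Reagents that add atoms: methyllithium, [Li]C
Why: Addition of methyllithium to a lactone: the bicyclic lithium hemiketalate formed at the hindered carbonyl persists at low temperature and so prevents a second addition, collapsing on work-up to the cis hydroxy methyl ketone (in equilibrium with its hemiketal).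

Step 21
Reactants: 30 cis hydroxy ketone
Product: 32 1-[(1R,4S)-4-hydroxy-1,2,2-trimethylcyclopentyl]ethan-1-one (trans hydroxy ketone), via trans 4-nitrobenzoate 31 (not isolated)
Conditions: 4-nitrobenzoic acid, PPh3, DIAD, THF, 0 °C → rt; then K2CO3 (cat.), MeOH, rt
Reagents that add atoms: 4-nitrobenzoic acid, O=C(O)c1ccc(cc1)[N+](=O)[O-]
Why: Mitsunobu inversion: 4-nitrobenzoate, the acid of choice for hindered secondary alcohols, displaces the oxyphosphonium group by SN2 so that the ring oxygen becomes trans to the acetyl group (the 3'S centre of the target), and mild methanolysis of the activated aryl ester frees the alcohol while the quaternary centre, having no α-hydrogen, cannot epimerise.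

Step 22
Reactants: 32 trans hydroxy ketone; 22 C8'–C15' trienal
Product: 34 aldol adduct (β-hydroxy ketone; C8' epimers), via dilithium enolate 33 (not isolated)
Conditions: LiN(iPr)2 (2.1 equiv), THF, -78 °C; then 22, -78 °C; AcOH
Reagents that add atoms: none
Why: Directed aldol addition: the base forms the alkoxide and the only possible enolate (the methyl side, the other α-carbon being quaternary), which adds 1,2 to the α-methyl enal at low temperature to form C7'–C8'; the new carbinol centre is unselective and irrelevant because it is oxidised in step 24.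

Step 23
Reactants: 34 aldol adduct
Product: 35 triol (C3', C8', C15' hydroxyls free)
Conditions: Bu4NF, AcOH, THF, 0 °C → rt
Reagents that add atoms: none
Why: Fluoride desilylation buffered with acetic acid removes the primary silyl ether without retro-aldol cleavage or dehydration of the β-hydroxy ketone.

Step 24
Reactants: 35 triol
Product: 36 (2E,4E,6E,8Z)-8-hydroxy-10-[(1R,4S)-4-hydroxy-1,2,2-trimethylcyclopentyl]-3,7-dimethyl-10-oxodeca-2,4,6,8-tetraenal (right half C15'–C6' with ring B, enolised diketone)
Conditions: MnO2 (excess), CH2Cl2, rt, dark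
Reagents that add atoms: none
Why: MnO2 oxidises the two allylic alcohols only (C15' to the aldehyde, C8' to the ketone, which enolises to the hydrogen-bonded diketone) and leaves the saturated C3' alcohol untouched.

Step 25
Reactants: 18 left-half phosphonium bromide; 36 right-half aldehyde
Product: 39 3,4-bis(tert-butyldimethylsilyl) ether of the target (all-E), via phosphorus ylide 37 (not isolated), via sodium enolate 38 (not isolated)
Conditions: NaOMe (2.2 equiv), MeOH–CH2Cl2, 0 °C → rt, dark; aq. AcOH; then toluene, 80 °C, dark
Reagents that add atoms: none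
Why: Wittig olefination: the polyenyl ylide condenses with the C15' aldehyde while the diketone is held as its unreactive sodium enolate, and the 15Z isomer formed alongside is converted by brief heating into the more stable all-E isomer, the central disubstituted cis bond being the one that equilibrates most readily.

Step 26
Reactants: 39 bis-silyl ether of the target
Product: 40 (3S,4S,3'S,5'R)-3,4,3',8'-tetrahydroxy-7,8-didehydro-β,κ-caroten-6'-one (CNP0114063.1)
Conditions: Bu4NF, AcOH, THF, rt, dark
Reagents that add atoms: none
Why: Fluoride cleavage of the two secondary silyl ethers under acetic acid buffering, conditions tolerated by the polyene, the triple bond and the enolised diketone, releases the target.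

**Compound list**

1 | safranal (2,6,6-trimethylcyclohexa-1,3-diene-1-carbaldehyde) | CC1=C(C=O)C(C)(C)CC=C1 | starting material
2 | 1-ethynyl-2,6,6-trimethylcyclohexa-1,3-diene | CC1=C(C#C)C(C)(C)CC=C1 | intermediate
3 | (1R,6S)-3-ethynyl-2,4,4-trimethyl-7-oxabicyclo[4.1.0]hept-2-ene | CC1=C(C#C)C(C)(C)C[C@@H]2O[C@H]12 | intermediate
4 | (1S,2S)-4-ethynyl-3,5,5-trimethylcyclohex-3-ene-1,2-diol | CC1=C(C#C)C(C)(C)C[C@H](O)[C@H]1O | intermediate
5 | (3S,4S)-bis(tert-butyldimethylsilyl) ether of 4 | CC1=C(C#C)C(C)(C)C[C@H](O[Si](C)(C)C(C)(C)C)[C@H]1O[Si](C)(C)C(C)(C)C | intermediate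
6 | (bromoethynyl)trimethylsilane | C[Si](C)(C)C#CBr | starting material
7 | trimethylsilyl-capped ring A buta-1,3-diyne | CC1=C(C#CC#C[Si](C)(C)C)C(C)(C)C[C@H](O[Si](C)(C)C(C)(C)C)[C@H]1O[Si](C)(C)C(C)(C)C | intermediate
8 | (3S,4S)-bis-silyloxy ring A buta-1,3-diyne | CC1=C(C#CC#C)C(C)(C)C[C@H](O[Si](C)(C)C(C)(C)C)[C@H]1O[Si](C)(C)C(C)(C)C | intermediate
9 | (E)-3-methylpent-2-en-4-yn-1-ol | C#C/C(C)=C/CO | starting material
10 | tert-butyldimethylsilyl ether of 9 | C#C/C(C)=C/CO[Si](C)(C)C(C)(C)C | intermediate
11 | (1E,3E)-dienylzirconocene chloride from 10 (cyclopentadienyl rings written as σ-bonded) | Cl[Zr](/C=C/C(C)=C/CO[Si](C)(C)C(C)(C)C)(C1C=CC=C1)C1C=CC=C1 | intermediate (not isolated)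
12 | (2E,4E)-5-iodo-3-methylpenta-2,4-dien-1-ol tert-butyldimethylsilyl ether | I/C=C/C(C)=C/CO[Si](C)(C)C(C)(C)C | intermediate
13 | trimethylaluminium | C[Al](C)C | starting material
14 | (E)-alkenyldimethylalane (aluminium on C10, methyl on C9) | CC1=C(C#C/C(C)=C/[Al](C)C)C(C)(C)C[C@H](O[Si](C)(C)C(C)(C)C)[C@H]1O[Si](C)(C)C(C)(C)C | intermediate (not isolated)
15 | tris-silyl ether of (3S,4S,9E,11E,13E)-3,4-dihydroxy-7,8-didehydroretinol | CC1=C(C#C/C(C)=C/C=C/C(C)=C/CO[Si](C)(C)C(C)(C)C)C(C)(C)C[C@H](O[Si](C)(C)C(C)(C)C)[C@H]1O[Si](C)(C)C(C)(C)C | intermediate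
16 | (3S,4S)-3,4-bis(tert-butyldimethylsilyloxy)-7,8-didehydroretinol | CC1=C(C#C/C(C)=C/C=C/C(C)=C/CO)C(C)(C)C[C@H](O[Si](C)(C)C(C)(C)C)[C@H]1O[Si](C)(C)C(C)(C)C | intermediate
17 | C15 allylic bromide of 16 | CC1=C(C#C/C(C)=C/C=C/C(C)=C/CBr)C(C)(C)C[C@H](O[Si](C)(C)C(C)(C)C)[C@H]1O[Si](C)(C)C(C)(C)C | intermediate (not isolated)
18 | C15 triphenylphosphonium bromide of the left half | CC1=C(C#C/C(C)=C/C=C/C(C)=C/C[P+](c2ccccc2)(c2ccccc2)c2ccccc2)C(C)(C)C[C@H](O[Si](C)(C)C(C)(C)C)[C@H]1O[Si](C)(C)C(C)(C)C.[Br-] | intermediate
19 | propargyl alcohol (prop-2-yn-1-ol) | C#CCO | starting material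
20 | (E)-3-(dimethylalumino)-2-methylprop-2-en-1-ol dimethylaluminium alkoxide | C[Al](C)/C=C(\C)CO[Al](C)C | intermediate (not isolated)
21 | (2E,4E,6E)-8-(tert-butyldimethylsilyloxy)-2,6-dimethylocta-2,4,6-trien-1-ol | OC/C(C)=C/C=C/C(C)=C/CO[Si](C)(C)C(C)(C)C | intermediate
22 | (2E,4E,6E)-8-(tert-butyldimethylsilyloxy)-2,6-dimethylocta-2,4,6-trienal | O=C/C(C)=C/C=C/C(C)=C/CO[Si](C)(C)C(C)(C)C | intermediate
23 | (1R,3S)-(+)-camphoric acid | CC1(C)[C@@H](C(=O)O)CC[C@@]1(C)C(=O)O | starting material
24 | dimethyl (1R,3S)-1,2,2-trimethylcyclopentane-1,3-dicarboxylate | CC1(C)[C@@H](C(=O)OC)CC[C@@]1(C)C(=O)OC | intermediate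
25 | (1S,3R)-3-(methoxycarbonyl)-2,2,3-trimethylcyclopentane-1-carboxylic acid | CC1(C)[C@@H](C(=O)O)CC[C@@]1(C)C(=O)OC | intermediate
26 | methyl (1R)-1,2,2-trimethylcyclopent-3-ene-1-carboxylate | CC1(C)C=CC[C@@]1(C)C(=O)OC | intermediate
27 | (1R)-1,2,2-trimethylcyclopent-3-ene-1-carboxylic acid | CC1(C)C=CC[C@@]1(C)C(=O)O | intermediate
28 | (1S,4R,6S)-6-iodo-4,5,5-trimethyl-2-oxabicyclo[2.2.1]heptan-3-one | O=C1O[C@H]2C[C@]1(C)C(C)(C)[C@@H]2I | intermediate
29 | (1R,4R)-4,5,5-trimethyl-2-oxabicyclo[2.2.1]heptan-3-one | O=C1O[C@H]2C[C@]1(C)C(C)(C)C2 | intermediate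
30 | 1-[(1R,4R)-4-hydroxy-1,2,2-trimethylcyclopentyl]ethan-1-one (hydroxyl cis to acetyl) | CC(=O)[C@]1(C)C[C@H](O)CC1(C)C | intermediate
31 | (1S,3R)-3-acetyl-3,4,4-trimethylcyclopentyl 4-nitrobenzoate | CC(=O)[C@]1(C)C[C@@H](OC(=O)c2ccc(cc2)[N+](=O)[O-])CC1(C)C | intermediate (not isolated)
32 | 1-[(1R,4S)-4-hydroxy-1,2,2-trimethylcyclopentyl]ethan-1-one (hydroxyl trans to acetyl) | CC(=O)[C@]1(C)C[C@@H](O)CC1(C)C | intermediate
33 | dilithium alkoxide enolate of 32 | C=C(O[Li])[C@]1(C)C[C@@H](O[Li])CC1(C)C | intermediate (not isolated)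
34 | (4E,6E,8E)-3-hydroxy-1-[(1R,4S)-4-hydroxy-1,2,2-trimethylcyclopentyl]-4,8-dimethyl-10-(tert-butyldimethylsilyloxy)deca-4,6,8-trien-1-one, mixture of C8' (chain C3) epimers | CC(C)(C)[Si](C)(C)OC/C=C(C)/C=C/C=C(C)/C(O)CC(=O)[C@]1(C)C[C@@H](O)CC1(C)C | intermediate
35 | (4E,6E,8E)-3,10-dihydroxy-1-[(1R,4S)-4-hydroxy-1,2,2-trimethylcyclopentyl]-4,8-dimethyldeca-4,6,8-trien-1-one, mixture of C8' epimers | OC/C=C(C)/C=C/C=C(C)/C(O)CC(=O)[C@]1(C)C[C@@H](O)CC1(C)C | intermediate
36 | (2E,4E,6E,8Z)-8-hydroxy-10-[(1R,4S)-4-hydroxy-1,2,2-trimethylcyclopentyl]-3,7-dimethyl-10-oxodeca-2,4,6,8-tetraenal | O=C/C=C(C)/C=C/C=C(C)/C(O)=C/C(=O)[C@]1(C)C[C@@H](O)CC1(C)C | intermediate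
37 | triphenylphosphorus ylide from 18 | CC1=C(C#C/C(C)=C/C=C/C(C)=C/C=P(c2ccccc2)(c2ccccc2)c2ccccc2)C(C)(C)C[C@H](O[Si](C)(C)C(C)(C)C)[C@H]1O[Si](C)(C)C(C)(C)C | intermediate (not isolated)
38 | sodium enolate of the diketone 36 | O=C/C=C(C)/C=C/C=C(C)/C(O[Na])=C/C(=O)[C@]1(C)C[C@@H](O)CC1(C)C | intermediate (not isolated)
39 | 3,4-bis(tert-butyldimethylsilyl) ether of the target (all-E) | CC1=C(C#C/C(C)=C/C=C/C(C)=C/C=C/C=C(C)/C=C/C=C(C)/C(O)=C/C(=O)[C@]2(C)C[C@@H](O)CC2(C)C)C(C)(C)C[C@H](O[Si](C)(C)C(C)(C)C)[C@H]1O[Si](C)(C)C(C)(C)C | intermediate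
40 | (3S,4S,3'S,5'R)-3,4,3',8'-tetrahydroxy-7,8-didehydro-β,κ-caroten-6'-one (CNP0114063.1) | CC1=C(C#C/C(C)=C/C=C/C(C)=C/C=C/C=C(C)/C=C/C=C(C)/C(O)=C/C(=O)[C@]2(C)C[C@@H](O)CC2(C)C)C(C)(C)C[C@H](O)[C@H]1O | target

**Totals**

Total step count: 26.
Longest linear sequence: 13 steps (steps 14–26, from camphoric acid); the safranal branch reaches the target in 11 steps.

**Steps most likely to fail**

Step 2. The oxidant may discriminate poorly between the two faces of this unusual dienyne, or part of the material may be oxidised at the tetrasubstituted alkene, so that the epoxide is formed with low enantiomeric purity. The fallback replaces asymmetric induction by resolution. Starting from 2, epoxidation with the racemic form of the same MnCl complex (mCPBA, NMO, -78 °C) would give the racemic cis-epoxide F1. Hydrolysis under the conditions of step 3 would give the racemic trans-diol F2. Acylation with vinyl acetate and immobilised Candida antarctica lipase B, screened so that the (3R,4R) enantiomer is esterified at its less hindered hydroxyl, would give the (1R,2R)-monoacetate F3 and leave the (3S,4S)-diol 4. After chromatographic separation the route is rejoined at 4.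

Step 9. Metalation of the acidic diyne C–H or oligomerisation of the sensitive terminal diyne may outrun carbometalation, or the alane may be lost before it couples. The fallback sets C9=C10 by hydrozirconation and makes C8–C9 last. Iodide 12 would be coupled with propyne (Sonogashira, Pd(PPh3)2Cl2, CuI, Et3N) to give the silylated (2E,4E)-3-methylocta-2,4-dien-6-yn-1-ol F4. Cp2Zr(H)Cl would add syn with zirconium on the methyl-bearing alkyne carbon to give the alkenylzirconocene chloride F5, and iodine would convert it into the silylated (2E,4E,6E)-7-iodo-3-methylocta-2,4,6-trien-1-ol F6. Sonogashira coupling of F6 with ring A alkyne 5 (Pd(PPh3)4, CuI, Et3N) would give 15, where the route is rejoined; diyne 8 is then not needed.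

Step 25. The diketone enolate may add to the aldehyde of a second molecule (Knoevenagel-type self-condensation), or the acidic enol may quench the ylide, so that olefination stays incomplete. The fallback masks the diketone. From 36, TBSOTf and 2,6-lutidine would silylate the C3' hydroxyl and the enol oxygen to give the bis-silylated aldehyde F7. Reaction of F7 with ylide 37, preformed from 18 with NaN(SiMe3)2 in THF at -78 °C and followed by the same thermal equilibration, would give the tetra-silylated polyene F8. The fluoride treatment of step 26 would remove all four silyl groups, so the route is rejoined at 40.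

Further compounds
F1 | step 2 | racemic cis-epoxide of 2 (both enantiomers of 3) | CC1=C(C#C)C(C)(C)C[C@@H]2O[C@H]12.CC1=C(C#C)C(C)(C)C[C@H]2O[C@@H]12
F2 | step 2 | racemic trans-4-ethynyl-3,5,5-trimethylcyclohex-3-ene-1,2-diol (both enantiomers of 4) | CC1=C(C#C)C(C)(C)C[C@H](O)[C@H]1O.CC1=C(C#C)C(C)(C)C[C@@H](O)[C@@H]1O
F3 | step 2 | (1R,2R)-4-ethynyl-2-hydroxy-3,5,5-trimethylcyclohex-3-en-1-yl acetate | CC1=C(C#C)C(C)(C)C[C@@H](OC(C)=O)[C@@H]1O
F4 | step 9 | (2E,4E)-3-methylocta-2,4-dien-6-yn-1-ol tert-butyldimethylsilyl ether | CC#C/C=C/C(C)=C/CO[Si](C)(C)C(C)(C)C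
F5 | step 9 | alkenylzirconocene chloride from F4 (zirconium on the methyl-bearing carbon) | Cl[Zr](/C(C)=C/C=C/C(C)=C/CO[Si](C)(C)C(C)(C)C)(C1C=CC=C1)C1C=CC=C1
F6 | step 9 | (2E,4E,6E)-7-iodo-3-methylocta-2,4,6-trien-1-ol tert-butyldimethylsilyl ether | I/C(C)=C/C=C/C(C)=C/CO[Si](C)(C)C(C)(C)C
F7 | step 25 | bis-silylated 36 (C3' silyl ether and C8' silyl enol ether) | O=C/C=C(C)/C=C/C=C(C)/C(O[Si](C)(C)C(C)(C)C)=C/C(=O)[C@]1(C)C[C@@H](O[Si](C)(C)C(C)(C)C)CC1(C)C
F8 | step 25 | tetra-silylated target (C3, C4, C3' silyl ethers and C8' silyl enol ether) | CC1=C(C#C/C(C)=C/C=C/C(C)=C/C=C/C=C(C)/C=C/C=C(C)/C(O[Si](C)(C)C(C)(C)C)=C/C(=O)[C@]2(C)C[C@@H](O[Si](C)(C)C(C)(C)C)CC2(C)C)C(C)(C)C[C@H](O[Si](C)(C)C(C)(C)C)[C@H]1O[Si](C)(C)C(C)(C)C
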